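# Hanultarin (19): synthesis design

## The problem

Hanultarin (19) is the mono-(E)-ferulate of a C2-symmetric lignan diol. Its core is the acyclic chain C7–C8–C8′–C7′, with guaiacyl-bearing benzylic CH2 groups at the ends and a CH2O arm (C9, C9′) on each inner carbon. The three arenes are the only rings, so the task is to build a branched open chain, not to join rings. The only stereocentres are the adjacent methines C8 and C8′ (both R). They carry no heteroatom and are equivalent in the diol, so neither can direct the other: they must be made together or each set by its own external element. The two primary hydroxyls of the diol are homotopic, so mono-acylation has no regiochemical problem but is statistical. The fragile groups are three free phenols (easily oxidised), the cinnamate (a reducible alkene on a base-labile ester) and the 1,4-diol or hydroxy ester, which closes to a tetrahydrofuran under acid or Mitsunobu activation. Phenol protection must therefore come off without hydrogen, strong acid or strong base. The enabling feature is that C8 and C8′ each carry one benzylic carbon and one CH2O carbon. If C9 and C9′ are read as the stumps of two (E)-propenyl groups, C8 and C8′ become C4 and C5 of an octa-3,5-diene, the two γ-termini of a bis-allylic diester, and C7 and C7′ become the α-carbons of two arylacetates. Two [3,3] shifts then form C7–C8 and C7′–C8′ and copy two carbinol configurations onto C8 and C8′.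

## Retrosynthesis

**Ester and silyl ethers.** The acyl C–O bond at C9 and the three aryl O–Si bonds are cut: 19 comes from tris-silyl ester 18, and 18 from diol 14 and O-silyl ferulic acid 17 (from ferulic acid 15 via 16). Cutting the ester, not a C–C bond of the cinnamate, uses ferulic acid with its E-alkene already in place. Silyl protection is preferred to benzyl or acetal groups because buffered fluoride removes it without touching the cinnamate alkene or promoting tetrahydrofuran formation. Diol 14 is C2-symmetric, so only half of it has to be designed. The forward reaction must stop at one ester, which calls for limiting 17 and recycling 14.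

**C9 and C9′ as alkene stumps.** The C9–O and C9′–O bonds are traced to two C=C bonds: 14 comes from diene 12 by oxidative cleavage of two (E)-propenyl groups with reductive work-up. An alkene is preferred to an ester or ether at C9 because it survives the bases and radicals of the earlier steps and is exactly what a [3,3] shift leaves behind. Diene 12 has no chain oxygen. The cleavage must spare the electron-rich arenes and must not leave an epimerisable aldehyde standing next to C8.

**Traceless carboxyl groups at C7 and C7′.** Two C–CO2H bonds are added: 12 comes from diacid 11 by twofold hydrodecarboxylation. Placing a carboxyl on each benzylic carbon makes C7 and C7′ enolisable arylacetate α-carbons. Attaching the aryl groups later by cross-coupling at primary carbons would be less direct. The two extra stereocentres in 11 are of no consequence because both become CH2. The decarboxylation must tolerate alkenes, silyl ethers and electron-rich arenes.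

**Key disconnection, C7–C8 and C7′–C8′.** Diacid 11 comes from bis(arylacetate) 7 by two Ireland–Claisen shifts through intermediates 8, 9 and 10. Cutting these two bonds, not C8–C8′, replaces a stereoselective dimerisation or auxiliary-controlled alkylation by two intramolecular sigmatropic shifts whose facial sense is fixed by carbinol centres. Precursor 7 has only two stereocentres, both C–O, and is the diester of a symmetric diol. The forward step needs enolisation at both arylacetates, a methyl-equatorial transition state in both shifts, and completion of the second shift.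

**Ester bonds of 7.** The two acyl C–O bonds are cut to dienediol 6 and O-silyl homovanillic acid 3 (from homovanillic acid 1 via 2). The esterification must be neutral, because a dienyl carbinol ionises easily under acid.

**Diene and central C–C bond of 6.** The E,E-diene is traced to diyne 5 by trans-reduction, and the central sp–sp bond of 5 to two molecules of (S)-but-3-yn-2-ol (4) by oxidative homocoupling. Homocoupling halves the problem, and both carbinol centres are bought. The reduction must give the E,E-diene without touching the carbinols.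

## Roads not taken

Alternative 1: The cut is through C8–C8′ and C7–C7′, both made at once by head-to-head [2+2] dimerisation of two ferulate units, with C7–C7′ broken again afterwards. In the forward step the protected feruloyl imidazole A1, bound to a chiral phosphoric acid, is sensitised to its triplet by [Ir(dF(CF3)ppy)2(dtbbpy)]PF6 under visible light and dimerises to the all-trans cyclobutane A2.
- Merits: both halves come from ferulic acid, and the C8–C8′ bond and both stereocentres arise catalytically from achiral material. No stoichiometric chiral building block is needed.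
- Weak points: one bond is made only to be broken. Under electron-transfer conditions the cyclobutane bond most prone to reductive scission is C8–C8′, which lies between two acyl groups, not the wanted C7–C7′ bond. Cycloreversion to A1 is a further escape. The dimerisation must also control head-to-head against head-to-tail regiochemistry, the all-trans diastereomer and the enantiomer in one step. The acetal protecting groups need acid for removal, which invites tetrahydrofuran formation.
- Comparison: this road is more convergent and, unlike the chosen plan, does not discard two CO2 and two C2 units. Against that, every operation of the chosen plan has a known mechanistic basis, and its absolute configuration comes from a purchased carbinol, not from an untested selective ring opening.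

Alternative 2: The cut is at C8′–C9′ (CO as C9′) and at the lactone C–O bond. In the forward step the (E)-allylic alcohol A3 reacts with CO and H2 under a zerovalent palladium source, Pd2(dba)3, and a chiral bisphosphine of the BPPM type. Syn delivery of H and acyl to the E-alkene, then lactonisation, gives the trans lactone A4, which LiAlH4 would reduce to diol 14.
- Merits: both stereocentres and one C–C bond form in one catalytic step, no carbon is discarded, and 14 would be reached in fewer steps than by the chosen route.
- Weak points: good enantiocontrol in this cyclocarbonylation is tied to allylic alcohols with a terminal, 1,1-disubstituted alkene. A3 is a primary allylic alcohol with a trisubstituted alkene. It can ionise to a π-allyl palladium species, leading to hydrogenolysis or β,γ-unsaturated acids, or isomerise into conjugation with the arene. Both the trans relationship and the enantiomeric purity would rest on a substrate class without support. A3 also needs its own stereodefined alkene synthesis.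
- Comparison: this road is better in step and atom economy. The chosen plan offers predictable stereochemistry through ordered cyclic transition states.

Alternative 3: The cut is at C8–C9 and C8′–C9′ together. In the forward step the E-alkene A5 takes up two CO and two methanol molecules under divalent palladium, Pd(O2CCF3)2, a chiral bis(oxazoline)-type ligand and p-benzoquinone. Syn addition to the E-alkene gives the chiral succinate A6, and reduction would give the dibenzyl diol A7.
- Merits: this is the shortest route, since a symmetric alkene becomes the whole stereodefined core in one step.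
- Weak points: enantioselective bis(alkoxycarbonylation) works best on terminal and aryl-substituted alkenes, whereas internal 1,2-dialkyl alkenes react slowly and with poor facial discrimination. The alkyl–palladium intermediate from A5 has benzylic β-hydrogens, so β-hydride elimination to styrenyl mono-esters competes with the second carbonylation. The benzyl ethers of A7 cannot be removed by hydrogenolysis once the ferulate is attached, so protection would have to be redesigned.
- Comparison: this road is clearly better in step count and atom economy. The chosen plan offers secure control of both centres and a protecting-group scheme that fits the final ester.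

Key step: step 5

Assumption: the arylacetate enolate is taken to be silylated with aryl cis to OSiMe3. The configurations drawn at the aryl-bearing carbons of 9–11 rest on this and do not matter, because both centres become CH2 in step 6.

## Route

Step 1
Reactants: 1 homovanillic acid, (4-hydroxy-3-methoxyphenyl)acetic acid
Product: 3 [4-(tert-butyldimethylsilyloxy)-3-methoxyphenyl]acetic acid, via bis-silylated ester 2 (not isolated)
Conditions: TBSCl (2.4 equiv), imidazole, DMF, rt; then AcOH/THF/H2O, rt
Reagents that add atoms: tert-butyldimethylsilyl chloride (TBSCl), CC(C)(C)[Si](C)(C)Cl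
Why: Silylation of phenol and acid, then selective hydrolysis of the far more labile silyl ester under mild aqueous acid, which leaves the aryl silyl ether intact.

Step 2
Reactants: 4 (S)-but-3-yn-2-ol (2 equiv)
Product: 5 (2S,7S)-octa-3,5-diyne-2,7-diol
Conditions: CuCl (10 mol %), Me2NCH2CH2NMe2 (10 mol %), O2 (1 atm), acetone, rt
Reagents that add atoms: none
Why: Glaser–Hay oxidative homocoupling: two molecules of the terminal alkyne 4 are joined at their sp carbons, the two alkyne hydrogens leaving as water with O2 as the terminal oxidant. The carbinol centres are not involved and keep their S configuration.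

Step 3
Reactants: 5 (2S,7S)-octa-3,5-diyne-2,7-diol
Product: 6 (2S,3E,5E,7S)-octa-3,5-diene-2,7-diol
Conditions: LiAlH4 (4 equiv), THF, 0 °C → reflux; aq. NaOH work-up
Reagents that add atoms: none
Why: Alkoxide-directed trans-hydroalumination of each propargylic alcohol and protonolysis give the E-alkene at both ends, as known for conjugated diyne-diols; the carbinols are untouched.

Step 4
Reactants: 6 (2S,3E,5E,7S)-octa-3,5-diene-2,7-diol; 3 [4-(tert-butyldimethylsilyloxy)-3-methoxyphenyl]acetic acid (2.4 equiv)
Product: 7 (2S,3E,5E,7S)-octa-3,5-diene-2,7-diyl bis{[4-(tert-butyldimethylsilyloxy)-3-methoxyphenyl]acetate}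
Conditions: DCC, 4-(dimethylamino)pyridine (cat.), CH2Cl2, 0 °C → rt
Reagents that add atoms: none
Why: Steglich esterification acylates at oxygen under neutral conditions, so the ionisable dienyl carbinols keep constitution and configuration.

Step 5
Reactants: 7 (2S,3E,5E,7S)-octa-3,5-diene-2,7-diyl bis{[4-(tert-butyldimethylsilyloxy)-3-methoxyphenyl]acetate}
Product: 11 (2R,3S,4S,5R)-2,5-bis[4-(tert-butyldimethylsilyloxy)-3-methoxyphenyl]-3,4-di[(1E)-prop-1-enyl]hexanedioic acid, via bis(silyl ketene acetal) 8 (not isolated), via mono-rearranged silyl ester 9 (not isolated), via bis(trimethylsilyl) ester 10 (not isolated)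
Conditions: KN(SiMe3)2 (2.6 equiv), Me3SiCl (4 equiv), toluene/THF, −78 °C → rt, then 45 °C; aq. citric acid work-up
Reagents that add atoms: none
Why: Twofold Ireland–Claisen rearrangement: KN(SiMe3)2 deprotonates both arylacetate α-carbons and Me3SiCl traps the enolates as bis(silyl ketene acetal) 8, with aryl cis to OSiMe3. On warming, each allyl silyl ketene acetal undergoes a concerted suprafacial [3,3] shift through a six-membered chair transition state; the first ends on C4 and the second on C5 of the former diene, so the new bonds C7–C8 and C7′–C8′ end on adjacent carbons while the C–O bonds at the two carbinols break. The closest known reactions are the Ireland–Claisen rearrangement of secondary (E)-allylic arylacetates with 1,3-chirality transfer and twofold Claisen shifts across 2,4-diene-1,6-diols; no ring closes. C8 is controlled by the (S)-carbinol at C2 of the diene and C8′ by that at C7: with the carbinol methyl equatorial the new bond forms on the alkene face from which the C–O bond leaves, which for an (S)-carbinol and an E-alkene gives the 8R,8′R arrangement of the target (3S,4S in the numbering of 11) and leaves E-propenyl groups. The aryl-bearing centres C2 and C5 follow from the ketene acetal geometry in the same chair (2R,5R as drawn) and are erased in step 6, so only the facial selectivity at C8 and C8′ matters. The step needs methyl-equatorial over methyl-axial in both shifts, and completion of the more hindered second shift; the E-alkenes, the small carbinol methyl and the intramolecular nature of both shifts should secure this, and the centre formed first sits equatorially on the second chair and does not compete with carbinol control.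

Step 6
Reactants: 11 (2R,3S,4S,5R)-2,5-bis[4-(tert-butyldimethylsilyloxy)-3-methoxyphenyl]-3,4-di[(1E)-prop-1-enyl]hexanedioic acid
Product: 12 (2E,4S,5S,6E)-4,5-bis{[4-(tert-butyldimethylsilyloxy)-3-methoxyphenyl]methyl}octa-2,6-diene
Conditions: 9-mesityl-10-methylacridinium tetrafluoroborate (5 mol %), (PhS)2 (10 mol %), i-Pr2NEt (40 mol %), CF3CH2OH/EtOAc, 450 nm LEDs, rt
Reagents that add atoms: none
Why: Photoredox hydrodecarboxylation of arylacetic acids: the excited acridinium oxidises the carboxylate (directly or through the electron-rich arene), CO2 is lost, and the benzylic radical at C7 takes a hydrogen atom from PhSH formed from the disulfide co-catalyst. The stabilised benzylic radical has only 3- and 4-membered exo cyclisation modes onto the propenyl groups, so hydrogen transfer should win; C8 and C8′ are not touched.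

Step 7
Reactants: 12 (2E,4S,5S,6E)-4,5-bis{[4-(tert-butyldimethylsilyloxy)-3-methoxyphenyl]methyl}octa-2,6-diene
Product: 14 (2R,3R)-2,3-bis{[4-(tert-butyldimethylsilyloxy)-3-methoxyphenyl]methyl}butane-1,4-diol, via bis(ozonide) 13 (not isolated)
Conditions: O3, CH2Cl2, −78 °C (Sudan Red 7B end point); then NaBH4, MeOH, −78 → 0 °C
Reagents that add atoms: ozone, [O-][O+]=O
Why: Ozonolysis of the two 1,2-disubstituted alkenes, far more reactive than the arenes, gives the bis(ozonide), which NaBH4 reduces directly to the primary alcohols. No α-branched aldehyde is left standing, so C8 and C8′ should not epimerise.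

Step 8
Reactants: 15 ferulic acid, (2E)-3-(4-hydroxy-3-methoxyphenyl)prop-2-enoic acid
Product: 17 (2E)-3-[4-(tert-butyldimethylsilyloxy)-3-methoxyphenyl]prop-2-enoic acid, via bis-silylated ester 16 (not isolated)
Conditions: TBSCl (2.4 equiv), imidazole, DMF, rt; then AcOH/THF/H2O, rt
Reagents that add atoms: tert-butyldimethylsilyl chloride (TBSCl), CC(C)(C)[Si](C)(C)Cl
Why: Same silylation and selective silyl ester hydrolysis as in step 1; the E-alkene is not affected.

Step 9
Reactants: 14 (2R,3R)-2,3-bis{[4-(tert-butyldimethylsilyloxy)-3-methoxyphenyl]methyl}butane-1,4-diol (1.5 equiv); 17 (2E)-3-[4-(tert-butyldimethylsilyloxy)-3-methoxyphenyl]prop-2-enoic acid (1.0 equiv)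
Product: 18 (2R,3R)-4-hydroxy-2,3-bis{[4-(tert-butyldimethylsilyloxy)-3-methoxyphenyl]methyl}butyl (2E)-3-[4-(tert-butyldimethylsilyloxy)-3-methoxyphenyl]prop-2-enoate
Conditions: DCC, 4-(dimethylamino)pyridine (cat.), CH2Cl2, 0 °C, slow addition of 17; recovered 14 recycled
Reagents that add atoms: none
Why: Steglich mono-esterification of a C2-symmetric diol: the hydroxyls are homotopic, so only one mono-ester can form, and excess diol with limiting acid favours it over the diester. Mitsunobu and acidic conditions are avoided because they would close the 1,4-diol to a tetrahydrofuran.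

Step 10
Reactants: 18 (2R,3R)-4-hydroxy-2,3-bis{[4-(tert-butyldimethylsilyloxy)-3-methoxyphenyl]methyl}butyl (2E)-3-[4-(tert-butyldimethylsilyloxy)-3-methoxyphenyl]prop-2-enoate
Product: 19 hanultarin, (2R,3R)-4-hydroxy-2,3-bis[(4-hydroxy-3-methoxyphenyl)methyl]butyl (2E)-3-(4-hydroxy-3-methoxyphenyl)prop-2-enoate
Conditions: Bu4NF (3.3 equiv), AcOH (4 equiv), THF, 0 °C
Reagents that add atoms: none
Why: Fluoride cleaves aryl silyl ethers rapidly, and the acetic acid buffer protonates the phenoxides so the cinnamate ester is not cleaved. Any 1,4-acyl shift between the two hydroxyls would be degenerate because of the C2 symmetry.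

## Compound list

1 | homovanillic acid, (4-hydroxy-3-methoxyphenyl)acetic acid | COc1cc(CC(=O)O)ccc1O | starting material
2 | tert-butyldimethylsilyl [4-(tert-butyldimethylsilyloxy)-3-methoxyphenyl]acetate | COc1cc(CC(=O)O[Si](C)(C)C(C)(C)C)ccc1O[Si](C)(C)C(C)(C)C | intermediate
3 | [4-(tert-butyldimethylsilyloxy)-3-methoxyphenyl]acetic acid | COc1cc(CC(=O)O)ccc1O[Si](C)(C)C(C)(C)C | intermediate
4 | (S)-but-3-yn-2-ol | C[C@H](O)C#C | starting material
5 | (2S,7S)-octa-3,5-diyne-2,7-diol | C[C@H](O)C#CC#C[C@H](C)O | intermediate
6 | (2S,3E,5E,7S)-octa-3,5-diene-2,7-diol | C[C@H](O)/C=C/C=C/[C@H](C)O | intermediate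
7 | (2S,3E,5E,7S)-octa-3,5-diene-2,7-diyl bis{[4-(tert-butyldimethylsilyloxy)-3-methoxyphenyl]acetate} | C[C@H](OC(=O)Cc1ccc(O[Si](C)(C)C(C)(C)C)c(OC)c1)/C=C/C=C/[C@H](C)OC(=O)Cc1ccc(O[Si](C)(C)C(C)(C)C)c(OC)c1 | intermediate
8 | (2S,3E,5E,7S)-2,7-bis({(1Z)-2-[4-(tert-butyldimethylsilyloxy)-3-methoxyphenyl]-1-(trimethylsilyloxy)ethenyl}oxy)octa-3,5-diene | C[C@H](O/C(O[Si](C)(C)C)=C/c1ccc(O[Si](C)(C)C(C)(C)C)c(OC)c1)/C=C/C=C/[C@H](C)O/C(O[Si](C)(C)C)=C/c1ccc(O[Si](C)(C)C(C)(C)C)c(OC)c1 | intermediate
9 | trimethylsilyl (2R,3S,4E,6S)-2-[4-(tert-butyldimethylsilyloxy)-3-methoxyphenyl]-6-({(1Z)-2-[4-(tert-butyldimethylsilyloxy)-3-methoxyphenyl]-1-(trimethylsilyloxy)ethenyl}oxy)-3-[(1E)-prop-1-enyl]hept-4-enoate | C[Si](C)(C)OC(=O)[C@@H](c1ccc(O[Si](C)(C)C(C)(C)C)c(OC)c1)[C@@H](/C=C/C)/C=C/[C@H](C)O/C(O[Si](C)(C)C)=C/c1ccc(O[Si](C)(C)C(C)(C)C)c(OC)c1 | intermediate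
10 | bis(trimethylsilyl) (2R,3S,4S,5R)-2,5-bis[4-(tert-butyldimethylsilyloxy)-3-methoxyphenyl]-3,4-di[(1E)-prop-1-enyl]hexanedioate | C[Si](C)(C)OC(=O)[C@@H](c1ccc(O[Si](C)(C)C(C)(C)C)c(OC)c1)[C@@H](/C=C/C)[C@H](/C=C/C)[C@H](c1ccc(O[Si](C)(C)C(C)(C)C)c(OC)c1)C(=O)O[Si](C)(C)C | intermediate
11 | (2R,3S,4S,5R)-2,5-bis[4-(tert-butyldimethylsilyloxy)-3-methoxyphenyl]-3,4-di[(1E)-prop-1-enyl]hexanedioic acid | OC(=O)[C@@H](c1ccc(O[Si](C)(C)C(C)(C)C)c(OC)c1)[C@@H](/C=C/C)[C@H](/C=C/C)[C@H](c1ccc(O[Si](C)(C)C(C)(C)C)c(OC)c1)C(=O)O | intermediate
12 | (2E,4S,5S,6E)-4,5-bis{[4-(tert-butyldimethylsilyloxy)-3-methoxyphenyl]methyl}octa-2,6-diene | C/C=C/[C@H](Cc1ccc(O[Si](C)(C)C(C)(C)C)c(OC)c1)[C@H](/C=C/C)Cc1ccc(O[Si](C)(C)C(C)(C)C)c(OC)c1 | intermediate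
13 | 3,3′-[(2R,3R)-1,4-bis[4-(tert-butyldimethylsilyloxy)-3-methoxyphenyl]butane-2,3-diyl]bis(5-methyl-1,2,4-trioxolane), mixture of isomers at the trioxolane carbons | CC1OC(OO1)[C@H](Cc1ccc(O[Si](C)(C)C(C)(C)C)c(OC)c1)[C@H](C1OC(C)OO1)Cc1ccc(O[Si](C)(C)C(C)(C)C)c(OC)c1 | intermediate
14 | (2R,3R)-2,3-bis{[4-(tert-butyldimethylsilyloxy)-3-methoxyphenyl]methyl}butane-1,4-diol | OC[C@H](Cc1ccc(O[Si](C)(C)C(C)(C)C)c(OC)c1)[C@H](CO)Cc1ccc(O[Si](C)(C)C(C)(C)C)c(OC)c1 | intermediate
15 | ferulic acid, (2E)-3-(4-hydroxy-3-methoxyphenyl)prop-2-enoic acid | COc1cc(/C=C/C(=O)O)ccc1O | starting material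
16 | tert-butyldimethylsilyl (2E)-3-[4-(tert-butyldimethylsilyloxy)-3-methoxyphenyl]prop-2-enoate | COc1cc(/C=C/C(=O)O[Si](C)(C)C(C)(C)C)ccc1O[Si](C)(C)C(C)(C)C | intermediate
17 | (2E)-3-[4-(tert-butyldimethylsilyloxy)-3-methoxyphenyl]prop-2-enoic acid | COc1cc(/C=C/C(=O)O)ccc1O[Si](C)(C)C(C)(C)C | intermediate
18 | (2R,3R)-4-hydroxy-2,3-bis{[4-(tert-butyldimethylsilyloxy)-3-methoxyphenyl]methyl}butyl (2E)-3-[4-(tert-butyldimethylsilyloxy)-3-methoxyphenyl]prop-2-enoate | COc1cc(/C=C/C(=O)OC[C@H](Cc2ccc(O[Si](C)(C)C(C)(C)C)c(OC)c2)[C@H](CO)Cc2ccc(O[Si](C)(C)C(C)(C)C)c(OC)c2)ccc1O[Si](C)(C)C(C)(C)C | intermediate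
19 | hanultarin, (2R,3R)-4-hydroxy-2,3-bis[(4-hydroxy-3-methoxyphenyl)methyl]butyl (2E)-3-(4-hydroxy-3-methoxyphenyl)prop-2-enoate | COc1cc(/C=C/C(=O)OC[C@H](Cc2ccc(O)c(OC)c2)[C@H](CO)Cc2ccc(O)c(OC)c2)ccc1O | target

## Step count and risks

Total: 10 steps. Longest linear sequence: 8 steps from 4 (steps 2, 3, 4, 5, 6, 7, 9, 10). Steps 1 and 8 are one-step side branches.

**Step 5 (key step).** The second shift may lag behind the first, because its alkene terminus then carries a branched carbon. The remaining silyl ketene acetal could then be lost to hydrolysis, or to fragmentation into an arylketene and a dienyl alkoxide, before it rearranges. Partial passage through a methyl-axial transition state would erode the configuration at C8′. Fallback: the same two bonds are formed by a thermal orthoester Claisen, which avoids ester enolates and also bypasses step 6. It sets out from 6 and returns at 12. Dienediol 6 is heated with MeC(OEt)3 and catalytic propanoic acid at 140 °C (twofold Johnson–Claisen, same chair and same chirality transfer) to give diethyl (3S,4S)-3,4-di[(1E)-prop-1-enyl]hexanedioate F1. LiOH saponification gives (3S,4S)-3,4-di[(1E)-prop-1-enyl]hexanedioic acid F2, and diisopropylcarbodiimide with N-hydroxyphthalimide gives bis(1,3-dioxoisoindolin-2-yl) (3S,4S)-3,4-di[(1E)-prop-1-enyl]hexanedioate F3. Commercial (4-bromo-2-methoxyphenoxy)(tert-butyl)dimethylsilane F4 is converted with Mg/LiCl and then ZnCl2 into [4-(tert-butyldimethylsilyloxy)-3-methoxyphenyl]zinc chloride F5. Decarboxylative arylation of F3 with F5 under Fe(acac)3 and 1,2-bis(diphenylphosphino)benzene puts the aryl groups on C7 and C7′ and gives 12.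

**Step 6.** Single-electron oxidation of the electron-rich arenes or of the product may compete with carboxylate oxidation. Reversible thiyl-radical addition to the propenyl groups (hydrothiolation, or 5-exo closure across the 1,5-diene) may consume the co-catalyst, and the second decarboxylation may stop short. Fallback: reductive fragmentation of a redox-active ester, with no thiyl radical or arene oxidation. It sets out from 11 and returns at 12. Diacid 11 is converted with diisopropylcarbodiimide and N-hydroxyphthalimide into bis(1,3-dioxoisoindolin-2-yl) (2R,3S,4S,5R)-2,5-bis[4-(tert-butyldimethylsilyloxy)-3-methoxyphenyl]-3,4-di[(1E)-prop-1-enyl]hexanedioate F6. This is reduced with NiCl2·6H2O, 4,4′-di-tert-butyl-2,2′-bipyridine, Zn and PhSiH3 in THF/DMF/i-PrOH at 40 °C to 12.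

**Step 7.** Ozone may attack the silyloxy-methoxy arenes once the alkenes are consumed, or reduction of the ozonide may be incomplete. Fallback: glycol cleavage without ozone, setting out from 12 and returning at 14. Dihydroxylation with K2OsO2(OH)4 and N-methylmorpholine N-oxide gives (4R,5R)-4,5-bis{[4-(tert-butyldimethylsilyloxy)-3-methoxyphenyl]methyl}octane-2,3,6,7-tetraol F7 (mixture at the carbinol carbons). NaIO4 cleaves it to (2R,3R)-2,3-bis{[4-(tert-butyldimethylsilyloxy)-3-methoxyphenyl]methyl}butanedial F8, which is reduced at once with NaBH4 to 14 so that the α-centres do not epimerise.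

**Step 9.** Over-acylation to the diester and incomplete conversion are inherent in a statistical reaction on two homotopic hydroxyls, so material is lost to recycling. Fallback: differentiate the hydroxyls before acylation, setting out from 14 and returning at 19. The monosodium alkoxide of 14 (NaH, 1 equiv, THF) is silylated with TBSCl to (2R,3R)-4-(tert-butyldimethylsilyloxy)-2,3-bis{[4-(tert-butyldimethylsilyloxy)-3-methoxyphenyl]methyl}butan-1-ol F9. Steglich esterification with excess 17 gives (2R,3R)-4-(tert-butyldimethylsilyloxy)-2,3-bis{[4-(tert-butyldimethylsilyloxy)-3-methoxyphenyl]methyl}butyl (2E)-3-[4-(tert-butyldimethylsilyloxy)-3-methoxyphenyl]prop-2-enoate F10. Removal of all four silyl groups with Bu4NF/AcOH in THF at rt gives 19.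

## Further compounds

F1 | step 5 | diethyl (3S,4S)-3,4-di[(1E)-prop-1-enyl]hexanedioate | CCOC(=O)C[C@@H](/C=C/C)[C@H](/C=C/C)CC(=O)OCC
F2 | step 5 | (3S,4S)-3,4-di[(1E)-prop-1-enyl]hexanedioic acid | OC(=O)C[C@@H](/C=C/C)[C@H](/C=C/C)CC(=O)O
F3 | step 5 | bis(1,3-dioxoisoindolin-2-yl) (3S,4S)-3,4-di[(1E)-prop-1-enyl]hexanedioate | O=C(C[C@@H](/C=C/C)[C@H](/C=C/C)CC(=O)ON1C(=O)c2ccccc2C1=O)ON1C(=O)c2ccccc2C1=O
F4 | step 5 | (4-bromo-2-methoxyphenoxy)(tert-butyl)dimethylsilane | COc1cc(Br)ccc1O[Si](C)(C)C(C)(C)C
F5 | step 5 | [4-(tert-butyldimethylsilyloxy)-3-methoxyphenyl]zinc chloride | COc1cc([Zn]Cl)ccc1O[Si](C)(C)C(C)(C)C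
F6 | step 6 | bis(1,3-dioxoisoindolin-2-yl) (2R,3S,4S,5R)-2,5-bis[4-(tert-butyldimethylsilyloxy)-3-methoxyphenyl]-3,4-di[(1E)-prop-1-enyl]hexanedioate | O=C(ON1C(=O)c2ccccc2C1=O)[C@@H](c1ccc(O[Si](C)(C)C(C)(C)C)c(OC)c1)[C@@H](/C=C/C)[C@H](/C=C/C)[C@H](c1ccc(O[Si](C)(C)C(C)(C)C)c(OC)c1)C(=O)ON1C(=O)c2ccccc2C1=O
F7 | step 7 | (4R,5R)-4,5-bis{[4-(tert-butyldimethylsilyloxy)-3-methoxyphenyl]methyl}octane-2,3,6,7-tetraol, mixture at C2, C3, C6 and C7 | CC(O)C(O)[C@H](Cc1ccc(O[Si](C)(C)C(C)(C)C)c(OC)c1)[C@H](C(O)C(C)O)Cc1ccc(O[Si](C)(C)C(C)(C)C)c(OC)c1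
F8 | step 7 | (2R,3R)-2,3-bis{[4-(tert-butyldimethylsilyloxy)-3-methoxyphenyl]methyl}butanedial | O=C[C@H](Cc1ccc(O[Si](C)(C)C(C)(C)C)c(OC)c1)[C@H](C=O)Cc1ccc(O[Si](C)(C)C(C)(C)C)c(OC)c1
F9 | step 9 | (2R,3R)-4-(tert-butyldimethylsilyloxy)-2,3-bis{[4-(tert-butyldimethylsilyloxy)-3-methoxyphenyl]methyl}butan-1-ol | OC[C@H](Cc1ccc(O[Si](C)(C)C(C)(C)C)c(OC)c1)[C@H](CO[Si](C)(C)C(C)(C)C)Cc1ccc(O[Si](C)(C)C(C)(C)C)c(OC)c1
F10 | step 9 | (2R,3R)-4-(tert-butyldimethylsilyloxy)-2,3-bis{[4-(tert-butyldimethylsilyloxy)-3-methoxyphenyl]methyl}butyl (2E)-3-[4-(tert-butyldimethylsilyloxy)-3-methoxyphenyl]prop-2-enoate | COc1cc(/C=C/C(=O)OC[C@H](Cc2ccc(O[Si](C)(C)C(C)(C)C)c(OC)c2)[C@H](CO[Si](C)(C)C(C)(C)C)Cc2ccc(O[Si](C)(C)C(C)(C)C)c(OC)c2)ccc1O[Si](C)(C)C(C)(C)C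
A1 | alternative 1 | (2E)-3-[3-methoxy-4-(methoxymethoxy)phenyl]-1-(1-methylimidazol-2-yl)prop-2-en-1-one | COCOc1ccc(/C=C/C(=O)c2nccn2C)cc1OC
A2 | alternative 1 | all-trans head-to-head cyclobutane dimer of A1, [3,4-bis(3-methoxy-4-methoxymethoxyphenyl)cyclobutane-1,2-diyl]bis[(1-methylimidazol-2-yl)methanone], acyl-bearing carbons configured as C8 and C8′ | O=C(c1nccn1C)[C@@H]1[C@@H](c2ccc(OCOC)c(OC)c2)[C@H](c2ccc(OCOC)c(OC)c2)[C@H]1C(=O)c1nccn1C
A3 | alternative 2 | (2E)-4-[4-(tert-butyldimethylsilyloxy)-3-methoxyphenyl]-2-{[4-(tert-butyldimethylsilyloxy)-3-methoxyphenyl]methyl}but-2-en-1-ol | OC/C(Cc1ccc(O[Si](C)(C)C(C)(C)C)c(OC)c1)=C/Cc1ccc(O[Si](C)(C)C(C)(C)C)c(OC)c1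
A4 | alternative 2 | (3R,4R)-3,4-bis{[4-(tert-butyldimethylsilyloxy)-3-methoxyphenyl]methyl}oxolan-2-one | O=C1OC[C@H](Cc2ccc(O[Si](C)(C)C(C)(C)C)c(OC)c2)[C@H]1Cc1ccc(O[Si](C)(C)C(C)(C)C)c(OC)c1
A5 | alternative 3 | (2E)-1,4-bis(4-benzyloxy-3-methoxyphenyl)but-2-ene | COc1cc(C/C=C/Cc2ccc(OCc3ccccc3)c(OC)c2)ccc1OCc1ccccc1
A6 | alternative 3 | dimethyl (2R,3R)-2,3-bis[(4-benzyloxy-3-methoxyphenyl)methyl]butanedioate | COC(=O)[C@H](Cc1ccc(OCc2ccccc2)c(OC)c1)[C@H](C(=O)OC)Cc1ccc(OCc2ccccc2)c(OC)c1
A7 | alternative 3 | (2R,3R)-2,3-bis[(4-benzyloxy-3-methoxyphenyl)methyl]butane-1,4-diol | OC[C@H](Cc1ccc(OCc2ccccc2)c(OC)c1)[C@H](CO)Cc1ccc(OCc2ccccc2)c(OC)c1
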